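The oxolane is disconnected at O1–C2, the ring CH2 next to C3 that carries the carbinol side chain. Because C2 is β to the benzylic carbon through C3, at the ketone oxidation level it can be introduced as the aminomethylene carbon of an enaminone. A one-pot aminomethylenation–cyclisation of an enantioenriched acyclic γ-hydroxy aryl ketone therefore builds C2–C3 and closes the ring through O1–C2 as a 3-aroyl-4,5-dihydrofuran (cyclic vinylogous ester). Its C2=C3 double bond is then hydrogenated anti to the C4 benzyl group, which gives the contra-thermodynamic cis C3/C4 relationship, and a reagent-controlled ketone reduction sets the carbinol centre.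

Key step: step 4

Assumption: the benzyl ethers 1 and 4 are taken as purchasable; if not, each is one benzylation (BnBr, K2CO3) from 5-bromo-2-methoxyphenol or 3-hydroxy-4-methoxyacetophenone.

Step 1
Reactants: 1 2-(benzyloxy)-4-bromo-1-methoxybenzene; 2 prop-2-en-1-ol (allyl alcohol)
Product: 3 3-[3-(benzyloxy)-4-methoxyphenyl]propanal
Conditions: Pd(OAc)2 (3 mol%), Bu4NCl, NaHCO3, DMF, 90 °C
Reagents that add atoms: none
Why: Heck arylation of allyl alcohol under ligand-free phase-transfer conditions: the aryl–palladium species adds to the terminal alkene carbon and β-hydride elimination towards the carbinol carbon gives an enol that tautomerises to the 3-arylpropanal; no stereocentre is formed.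

Step 2
Reactants: 4 1-[3-(benzyloxy)-4-methoxyphenyl]ethan-1-one
Product: 5 1-[3-(benzyloxy)-4-methoxyphenyl]-2-bromoethan-1-one
Conditions: CuBr2 (2.1 equiv), EtOAc–CHCl3, reflux
Reagents that add atoms: copper dibromide, Br[Cu]Br
Why: Selective α-monobromination of an aryl methyl ketone through its enol with CuBr2, a method that normally leaves electron-rich alkoxyarenes unbrominated and benzyl ethers intact.

Step 3
Reactants: 3 3-[3-(benzyloxy)-4-methoxyphenyl]propanal (2 equiv); 5 1-[3-(benzyloxy)-4-methoxyphenyl]-2-bromoethan-1-one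
Product: 7 (3R)-1-[3-(benzyloxy)-4-methoxyphenyl]-3-{[3-(benzyloxy)-4-methoxyphenyl]methyl}-4-hydroxybutan-1-one, via keto aldehyde 6 (not isolated)
Conditions: (2R,5S)-2-tert-butyl-3,5-dimethylimidazolidin-4-one·TfOH (20 mol%), Ru(bpy)3Cl2 (0.5 mol%), 2,6-lutidine, DMF, visible light, 23 °C; then CH2Cl2–MeOH, NaBH4, −78 °C
Reagents that add atoms: none
Why: Photoredox organocatalytic α-alkylation of an aldehyde (enamine catalysis merged with Ru(bpy)3Cl2 photoredox catalysis): the phenacyl radical from 5 adds to the E-enamine of 3 on the Si face left open by the (2R,5S)-imidazolidinone, which sets the R configuration of the future oxolane C4, and NaBH4 at −78 °C then reduces the aldehyde chemoselectively beside the aryl ketone before the α-stereocentre can epimerise.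

Step 4
Reactants: 7 (3R)-1-[3-(benzyloxy)-4-methoxyphenyl]-3-{[3-(benzyloxy)-4-methoxyphenyl]methyl}-4-hydroxybutan-1-one
Product: 9 [(4R)-4-{[3-(benzyloxy)-4-methoxyphenyl]methyl}-4,5-dihydrofuran-3-yl][3-(benzyloxy)-4-methoxyphenyl]methanone, via enaminone 8 (not isolated)
Conditions: tert-butoxybis(dimethylamino)methane (2.5 equiv), toluene, 90 °C; then AcOH–H2O, 60 °C
Reagents that add atoms: tert-butoxybis(dimethylamino)methane, CN(C)C(OC(C)(C)C)N(C)C
Why: The aminal ester condenses with the only enolisable position of 7 (the CH2 between the ketone and the branched carbon) to give enaminone 8, whose aminomethylene carbon is the future ring C2. On acidification 8 is protonated at the α-carbon to an α-acyl iminium ion, the tethered primary hydroxyl adds to the iminium carbon, and loss of dimethylamine from the N,O-acetal gives the cyclic vinylogous ester 9; the closest known reaction types are the enaminone route to chromones and 2,3-dihydro-4-pyranones and the cyclodehydration that ends the Korte acyl-lactone rearrangement. The five-membered ring closes by 5-exo-trig attack of oxygen on the exocyclic C=N+ bond, which avoids the formally 5-endo substitution on the neutral enaminone. No new stereocentre is formed: the C4 centre set in step 3 is not α to a carbonyl in 7 or 8 and sits at the non-acidic γ-position of 9 under the acidic finish, so it should be carried through unchanged. The step needs oxygen to attack the aminomethylene carbon and not the ketone carbon (which would lead to a 2-aryl-dihydrofuran); this is secured because the ketone carbonyl of 8 is deactivated as a vinylogous amide, the iminium carbon is the most electrophilic site, and expulsion of the protonated amine is irreversible.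

Step 5
Reactants: 9 [(4R)-4-{[3-(benzyloxy)-4-methoxyphenyl]methyl}-4,5-dihydrofuran-3-yl][3-(benzyloxy)-4-methoxyphenyl]methanone
Product: 10 [(3S,4R)-4-[(3-hydroxy-4-methoxyphenyl)methyl]oxolan-3-yl](3-hydroxy-4-methoxyphenyl)methanone
Conditions: H2 (1–3 bar), 10% Pd/C, EtOAc–MeOH, rt, stopped after uptake of three equivalents
Reagents that add atoms: none
Why: Heterogeneous syn-hydrogenation of the C2=C3 enol-ether double bond from the face opposite the C4 benzyl group (held pseudoaxial by allylic strain with the aroyl group) delivers hydrogen to C3 trans to the benzyl group, so aroyl and benzyl end up cis (3S,4R), while both aryl benzyl ethers are hydrogenolysed in the same operation.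

Step 6
Reactants: 10 [(3S,4R)-4-[(3-hydroxy-4-methoxyphenyl)methyl]oxolan-3-yl](3-hydroxy-4-methoxyphenyl)methanone
Product: 11 (S)-[(3S,4R)-4-[(3-hydroxy-4-methoxyphenyl)methyl]oxolan-3-yl](3-hydroxy-4-methoxyphenyl)methanol
Conditions: 2-methyl-CBS-oxazaborolidine (1.0 equiv, enantiomer chosen for the S carbinol centre of 11), BH3·SMe2 (4 equiv), THF, −20 °C; MeOH quench
Reagents that add atoms: none
Why: Corey–Bakshi–Shibata reduction: the oxazaborolidine–borane complex binds the ketone with the aryl group as the large substituent and delivers hydride to give the S carbinol by reagent control, the phenols being masked in the flask as aryloxyboranes that methanol cleaves on work-up, and the non-basic conditions should not epimerise C3.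

Compound list
1 | 2-(benzyloxy)-4-bromo-1-methoxybenzene | COc1ccc(Br)cc1OCc1ccccc1 | starting material
2 | prop-2-en-1-ol | C=CCO | starting material
3 | 3-[3-(benzyloxy)-4-methoxyphenyl]propanal | COc1ccc(CCC=O)cc1OCc1ccccc1 | intermediate
4 | 1-[3-(benzyloxy)-4-methoxyphenyl]ethan-1-one | COc1ccc(C(C)=O)cc1OCc1ccccc1 | starting material
5 | 1-[3-(benzyloxy)-4-methoxyphenyl]-2-bromoethan-1-one | COc1ccc(C(=O)CBr)cc1OCc1ccccc1 | intermediate
6 | (2R)-4-[3-(benzyloxy)-4-methoxyphenyl]-2-{[3-(benzyloxy)-4-methoxyphenyl]methyl}-4-oxobutanal | COc1ccc(C[C@@H](C=O)CC(=O)c2ccc(OC)c(OCc3ccccc3)c2)cc1OCc1ccccc1 | intermediate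
7 | (3R)-1-[3-(benzyloxy)-4-methoxyphenyl]-3-{[3-(benzyloxy)-4-methoxyphenyl]methyl}-4-hydroxybutan-1-one | COc1ccc(C[C@@H](CO)CC(=O)c2ccc(OC)c(OCc3ccccc3)c2)cc1OCc1ccccc1 | intermediate
8 | (3R)-1-[3-(benzyloxy)-4-methoxyphenyl]-3-{[3-(benzyloxy)-4-methoxyphenyl]methyl}-2-[(dimethylamino)methylidene]-4-hydroxybutan-1-one (alkene geometry not controlled) | COc1ccc(C[C@@H](CO)C(=CN(C)C)C(=O)c2ccc(OC)c(OCc3ccccc3)c2)cc1OCc1ccccc1 | intermediate
9 | [(4R)-4-{[3-(benzyloxy)-4-methoxyphenyl]methyl}-4,5-dihydrofuran-3-yl][3-(benzyloxy)-4-methoxyphenyl]methanone | COc1ccc(C[C@H]2COC=C2C(=O)c2ccc(OC)c(OCc3ccccc3)c2)cc1OCc1ccccc1 | intermediate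
10 | [(3S,4R)-4-[(3-hydroxy-4-methoxyphenyl)methyl]oxolan-3-yl](3-hydroxy-4-methoxyphenyl)methanone (3,4-cis) | COc1ccc(C[C@H]2COC[C@H]2C(=O)c2ccc(OC)c(O)c2)cc1O | intermediate
11 | (S)-[(3S,4R)-4-[(3-hydroxy-4-methoxyphenyl)methyl]oxolan-3-yl](3-hydroxy-4-methoxyphenyl)methanol (3,4-cis) | COc1ccc(C[C@H]2COC[C@H]2[C@H](O)c2ccc(OC)c(O)c2)cc1O | target

Total step count: 6. Longest linear sequence: 5 steps (steps 1, 3, 4, 5, 6); step 2 prepares the second fragment.

Steps most likely to fail

Step 4. The aminomethylenation may stall at the hindered, β-branched α-methylene group. The cyclic hemiketal form of 7 may dehydrate to a 5-aryl-2,3-dihydrofuran, or ring closure may occur at the ketone carbon. The fallback sets out from 7 and comes back at 9. The primary hydroxyl is silylated (TBSCl, imidazole, DMF) to (3R)-1-[3-(benzyloxy)-4-methoxyphenyl]-3-{[3-(benzyloxy)-4-methoxyphenyl]methyl}-4-[(tert-butyldimethylsilyl)oxy]butan-1-one F1, which removes the hemiketal equilibrium. Claisen formylation (NaH, HCO2Et, THF) gives the 2-(hydroxymethylidene) ketone F2. TsOH·H2O in wet THF then cleaves the silyl ether, and the freed hydroxyl forms a hemiacetal at the aldehyde carbon and loses water, the same cyclodehydration that ends the Korte acyl-lactone rearrangement, to give 9.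

Step 5. Facial discrimination may be incomplete (some trans ketone), the push–pull alkene may saturate slowly, or the aryl ketone may be over-reduced. The fallback sets out from 9 and comes back at 10. Rhodium-catalysed 1,4-hydrosilylation (Et3SiH, RhCl(PPh3)3, toluene, 60 °C) gives the triethylsilyl enol ether {[(4R)-4-{[3-(benzyloxy)-4-methoxyphenyl]methyl}oxolan-3-ylidene][3-(benzyloxy)-4-methoxyphenyl]methoxy}triethylsilane F3. Kinetic protonation (Bu4NF, AcOH, THF, −78 °C) from the face opposite the C4 benzyl group should give the benzyl-protected cis ketone [(3S,4R)-4-{[3-(benzyloxy)-4-methoxyphenyl]methyl}oxolan-3-yl][3-(benzyloxy)-4-methoxyphenyl]methanone F4. A brief hydrogenolysis (H2, Pd/C, EtOAc), which now only has to remove the benzyl groups, gives 10.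

Step 6. Reagent control may be eroded: the free phenols consume borane and may open an uncatalysed reduction pathway, and the intrinsic Felkin–Anh preference of the cis ketone opposes the catalyst, so the carbinol epimer may form. The fallback sets out from 10 and comes back at 11. Both phenols are silylated (TBSCl, imidazole, DMF) to the bis-silyl ketone [(3S,4R)-4-({3-[(tert-butyldimethylsilyl)oxy]-4-methoxyphenyl}methyl)oxolan-3-yl]{3-[(tert-butyldimethylsilyl)oxy]-4-methoxyphenyl}methanone F5. Reduction with stoichiometric 2-methyl-CBS-oxazaborolidine of the appropriate hand and catecholborane in toluene at −78 °C gives the bis-silyl S carbinol F6, from which any epimer is separated by chromatography. Bu4NF buffered with AcOH in THF then gives 11.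

Further compounds
F1 | step 4 | (3R)-1-[3-(benzyloxy)-4-methoxyphenyl]-3-{[3-(benzyloxy)-4-methoxyphenyl]methyl}-4-[(tert-butyldimethylsilyl)oxy]butan-1-one | COc1ccc(C[C@@H](CO[Si](C)(C)C(C)(C)C)CC(=O)c2ccc(OC)c(OCc3ccccc3)c2)cc1OCc1ccccc1
F2 | step 4 | (3R)-1-[3-(benzyloxy)-4-methoxyphenyl]-3-{[3-(benzyloxy)-4-methoxyphenyl]methyl}-4-[(tert-butyldimethylsilyl)oxy]-2-(hydroxymethylidene)butan-1-one | COc1ccc(C[C@@H](CO[Si](C)(C)C(C)(C)C)C(=CO)C(=O)c2ccc(OC)c(OCc3ccccc3)c2)cc1OCc1ccccc1
F3 | step 5 | {[(4R)-4-{[3-(benzyloxy)-4-methoxyphenyl]methyl}oxolan-3-ylidene][3-(benzyloxy)-4-methoxyphenyl]methoxy}triethylsilane | COc1ccc(C[C@H]2COCC2=C(O[Si](CC)(CC)CC)c2ccc(OC)c(OCc3ccccc3)c2)cc1OCc1ccccc1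
F4 | step 5 | [(3S,4R)-4-{[3-(benzyloxy)-4-methoxyphenyl]methyl}oxolan-3-yl][3-(benzyloxy)-4-methoxyphenyl]methanone | COc1ccc(C[C@H]2COC[C@H]2C(=O)c2ccc(OC)c(OCc3ccccc3)c2)cc1OCc1ccccc1
F5 | step 6 | [(3S,4R)-4-({3-[(tert-butyldimethylsilyl)oxy]-4-methoxyphenyl}methyl)oxolan-3-yl]{3-[(tert-butyldimethylsilyl)oxy]-4-methoxyphenyl}methanone | COc1ccc(C[C@H]2COC[C@H]2C(=O)c2ccc(OC)c(O[Si](C)(C)C(C)(C)C)c2)cc1O[Si](C)(C)C(C)(C)C
F6 | step 6 | (S)-[(3S,4R)-4-({3-[(tert-butyldimethylsilyl)oxy]-4-methoxyphenyl}methyl)oxolan-3-yl]{3-[(tert-butyldimethylsilyl)oxy]-4-methoxyphenyl}methanol | COc1ccc(C[C@H]2COC[C@H]2[C@H](O)c2ccc(OC)c(O[Si](C)(C)C(C)(C)C)c2)cc1O[Si](C)(C)C(C)(C)C
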